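**Retrosynthetic overview**

- The strategy rests on ring A (cyclohexane; C1 carries the oxanyl group, C3 the chlorine, C4 the bromine and methyl). The C3–Cl and tertiary C4–Br bonds are trans-diaxial with the C1 substituent equatorial. That is the outcome of bromide opening a C3/C4 chloronium ion at C4, a regiochemistry that BrCl addition to the alkene would not give.
- Disconnection 1 (key): the C4–Br bond of ring A, back to the trans-diaxial C3-chloro C4-hydroxy compound, by deoxybromination with retention through that chloronium ion.
- Disconnection 2: the chlorohydrin back to the ring A alkene, by chloride opening of an epoxide at C3, epoxide closure, and bromohydrin formation.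
- Disconnection 3: ring B (oxane; O1, C2 gem-dimethyl, C3 bromide, C6 quaternary) back to (−)-α-bisabolol by 6-endo bromoetherification.
- Ring order: ring A is bought with the terpene, ring B is closed in step 1, an oxirane is fused to ring A in step 3 and opened in step 4, and the last step closes no ring.

Key step: step 5

Assumption: commercial (−)-α-bisabolol (levomenol) is taken as the (S,S)-isomer of high enantiomeric purity, so that both carbon-only stereocentres of the target are bought.

**Route**

Step 1
Reactants: 1 (−)-α-bisabolol, (2S)-6-methyl-2-[(1S)-4-methylcyclohex-3-en-1-yl]hept-5-en-2-ol; 2 N-bromosuccinimide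
Product: 3 (3R,6S)-3-bromo-2,2,6-trimethyl-6-[(1S)-4-methylcyclohex-3-en-1-yl]oxane
Conditions: NBS (1.0 equiv), anhydrous CH2Cl2, −40 to 0 °C, dark; chromatography
Reagents that add atoms: N-bromosuccinimide, O=C1CCC(=O)N1Br
Why: Bromoetherification (6-endo halocyclisation): the tertiary hydroxyl traps the side-chain bromonium ion at its dimethyl-substituted carbon, while the ring A alkene, which has no nucleophile in reach without a boat, should be left alone, and a chair transition state with the cyclohexenyl group equatorial at C6 and oxygen entering anti to bromine should place the new C3 bromide equatorial and trans to the cyclohexenyl group (3R); the 5-exo oxolane isomer and the C3 epimer are expected by-products and are removed by chromatography.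

Step 2
Reactants: 3 (3R,6S)-3-bromo-2,2,6-trimethyl-6-[(1S)-4-methylcyclohex-3-en-1-yl]oxane; 2 N-bromosuccinimide
Product: 4 (1R,2R,4S)-2-bromo-4-[(2S,5R)-5-bromo-2,6,6-trimethyloxan-2-yl]-1-methylcyclohexan-1-ol
Conditions: NBS (1.1 equiv), acetone–H2O (4:1), 0 °C
Reagents that add atoms: N-bromosuccinimide, O=C1CCC(=O)N1Br; water, O
Why: Bromohydrin formation: bromonium ions form reversibly on both faces of the ring A alkene, but only the one on the face opposite the equatorial oxanyl group can be opened by water at the tertiary carbon in the trans-diaxial (Fürst–Plattner) mode, so the C4 hydroxyl should end up axial and cis to the C1 substituent and the C3 bromide axial and trans to it, as in the analogous limonene case.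

Step 3
Reactants: 4 (1R,2R,4S)-2-bromo-4-[(2S,5R)-5-bromo-2,6,6-trimethyloxan-2-yl]-1-methylcyclohexan-1-ol
Product: 5 (1R,4S,6S)-4-[(2S,5R)-5-bromo-2,6,6-trimethyloxan-2-yl]-1-methyl-7-oxabicyclo[4.1.0]heptane
Conditions: K2CO3 (2 equiv), MeOH, 0 °C to rt
Reagents that add atoms: none
Why: Intramolecular Williamson closure to the oxirane: the axial C4 alkoxide is antiperiplanar to the axial C3–Br bond and displaces it with inversion, giving the epoxide on the face cis to the oxanyl group, while the equatorial bromide of ring B, next to a quaternary carbon and with no antiperiplanar hydrogen, should resist both substitution and elimination.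

Step 4
Reactants: 5 (1R,4S,6S)-4-[(2S,5R)-5-bromo-2,6,6-trimethyloxan-2-yl]-1-methyl-7-oxabicyclo[4.1.0]heptane; 6 lithium chloride
Product: 7 (1R,2R,4S)-4-[(2S,5R)-5-bromo-2,6,6-trimethyloxan-2-yl]-2-chloro-1-methylcyclohexan-1-ol
Conditions: LiCl (5 equiv), AcOH (3 equiv), THF, rt
Reagents that add atoms: lithium chloride, [Li+].[Cl-]
Why: Epoxide to halohydrin opening with a lithium halide and acetic acid: under these weakly acidic, non-ionising conditions chloride should attack the secondary C3 from the face opposite the oxygen, which is both the less hindered carbon and the trans-diaxial trajectory in the half-chair that keeps the oxanyl group equatorial, so C3 is inverted (chlorine axial, trans to the C1 substituent) and the C4 hydroxyl stays axial.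

Step 5
Reactants: 7 (1R,2R,4S)-4-[(2S,5R)-5-bromo-2,6,6-trimethyloxan-2-yl]-2-chloro-1-methylcyclohexan-1-ol; 8 bromotrimethylsilane
Product: 10 (3R,6S)-3-bromo-6-[(1S,3R,4R)-4-bromo-3-chloro-4-methylcyclohexyl]-2,2,6-trimethyloxane (target), via trimethylsilyl ether 9 (not isolated)
Conditions: Me3SiBr (2 equiv), CH2Cl2, −40 to 0 °C, no base; cold aqueous NaHCO3 quench at full conversion
Reagents that add atoms: bromotrimethylsilane, C[Si](C)(C)Br
Why: Me3SiBr silylates the axial tertiary C4 hydroxyl and releases HBr; the protonated silyl ether then ionises with help from the antiperiplanar axial C3 chlorine to a chlorine-bridged tertiary cation on the ring A face opposite the oxanyl group, and bromide opens this chloronium ion at C4 from the face the oxygen left. The closest known reaction type is the conversion of trans-2-halo alcohols into trans-1,2-dihalides by HBr with retention through a bridged halonium ion, joined to the usual exchange of a tertiary alcohol for a tertiary bromide by Me3SiBr. No ring is closed; only the C4–Br bond of ring A is formed. The configuration at C4 is controlled by the axial C3 chlorine, since two inversions (chlorine in, bromide in) amount to retention, leaving bromine axial, cis to the C1 substituent and anti to chlorine (4R). The step needs bromide attack at C4 and not C3, substitution over elimination, and survival of the ditertiary ether of ring B: attack at C4 is both the more substituted carbon and the trans-diaxial opening, the chair is locked by the equatorial oxanyl group, and any alkene formed can re-add HBr through the same cation. Low temperature, the absence of base and a prompt quench, together with the lowered basicity of the ring B oxygen next to its C3 bromide, should spare ring B.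

**Compound list**

1 | (−)-α-bisabolol, (2S)-6-methyl-2-[(1S)-4-methylcyclohex-3-en-1-yl]hept-5-en-2-ol | O[C@](C)([C@H]1CCC(C)=CC1)CCC=C(C)C | starting material
2 | N-bromosuccinimide | O=C1CCC(=O)N1Br | starting material
3 | (3R,6S)-3-bromo-2,2,6-trimethyl-6-[(1S)-4-methylcyclohex-3-en-1-yl]oxane | CC1(C)O[C@](C)([C@H]2CCC(C)=CC2)CC[C@H]1Br | intermediate
4 | (1R,2R,4S)-2-bromo-4-[(2S,5R)-5-bromo-2,6,6-trimethyloxan-2-yl]-1-methylcyclohexan-1-ol | CC1(C)O[C@](C)([C@H]2CC[C@@](C)(O)[C@H](Br)C2)CC[C@H]1Br | intermediate
5 | (1R,4S,6S)-4-[(2S,5R)-5-bromo-2,6,6-trimethyloxan-2-yl]-1-methyl-7-oxabicyclo[4.1.0]heptane | CC1(C)O[C@](C)([C@H]2CC[C@@]3(C)O[C@H]3C2)CC[C@H]1Br | intermediate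
6 | lithium chloride | [Li+].[Cl-] | starting material
7 | (1R,2R,4S)-4-[(2S,5R)-5-bromo-2,6,6-trimethyloxan-2-yl]-2-chloro-1-methylcyclohexan-1-ol | CC1(C)O[C@](C)([C@H]2CC[C@@](C)(O)[C@H](Cl)C2)CC[C@H]1Br | intermediate
8 | bromotrimethylsilane | C[Si](C)(C)Br | starting material
9 | {[(1R,2R,4S)-4-[(2S,5R)-5-bromo-2,6,6-trimethyloxan-2-yl]-2-chloro-1-methylcyclohexyl]oxy}trimethylsilane | CC1(C)O[C@](C)([C@H]2CC[C@@](C)(O[Si](C)(C)C)[C@H](Cl)C2)CC[C@H]1Br | intermediate
10 | (3R,6S)-3-bromo-6-[(1S,3R,4R)-4-bromo-3-chloro-4-methylcyclohexyl]-2,2,6-trimethyloxane | CC1(C)O[C@](C)([C@H]2CC[C@@](C)(Br)[C@H](Cl)C2)CC[C@H]1Br | target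

**Count**

Total step count: 5. Longest linear sequence: 5 steps, from (−)-α-bisabolol.

**Steps most likely to fail**

Step 5. The electron-withdrawing C3 chlorine may slow ionisation of the C4–O bond so much that the acid instead opens the ditertiary ether of ring B, or the cation may lose a proton faster than it captures bromide. The fallback sets out from 7 and separates C–O cleavage from C–Br formation. Dehydration with SOCl2 in pyridine at 0 °C, an anti elimination that can only use the axial C5 hydrogen or a methyl hydrogen because the C3 hydrogen is equatorial, should give mainly the allylic chloride (3R,6S)-3-bromo-6-[(1S,5R)-5-chloro-4-methylcyclohex-3-en-1-yl]-2,2,6-trimethyloxane F1. Markovnikov hydrobromination of F1 with anhydrous HBr in CH2Cl2 at −78 °C then protonates C5, lets the pseudo-axial chlorine bridge the C4 cation, and delivers bromide anti to it. The fallback returns to the route at 10.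

Step 1. Oxygen attack at the secondary terminus (5-exo closure to an oxolane), modest facial selectivity at the new C3 centre of ring B, and partial consumption of the ring A alkene may together erode the yield of one isomer. The fallback sets out from 1 and uses a reversible, thermodynamically controlled oxymercuration in place of the kinetic bromonium closure. Hg(OCOCF3)2 in MeNO2 at −20 °C should give the 6-endo organomercurial [(3R,6S)-2,2,6-trimethyl-6-[(1S)-4-methylcyclohex-3-en-1-yl]oxan-3-yl]mercury trifluoroacetate F2 with mercury equatorial. Aqueous KBr exchanges this to bromo[(3R,6S)-2,2,6-trimethyl-6-[(1S)-4-methylcyclohex-3-en-1-yl]oxan-3-yl]mercury F3. Brominative demercuration of F3 with Br2 and LiBr in pyridine under O2, conditions that suppress the radical chain and moderate the bromine toward the ring alkene, should replace mercury by bromine largely with retention. The fallback returns to the route at 3.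

Step 4. Chloride attack may drift to the tertiary carbon, or the acid may trigger rearrangement of the epoxide to a ketone or allylic alcohol, or acetate may compete as the nucleophile. The fallback sets out from 3 and avoids the epoxide altogether. Direct chlorohydroxylation of the ring A alkene with trichloroisocyanuric acid in aqueous acetone at 0 °C should form the chloronium ion on the face opposite the oxanyl group and have water open it at the tertiary carbon in the trans-diaxial mode. This bypasses 4 and 5 and returns to the route at 7; it makes no compound outside the list (none F0).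

**Further compounds**

F1 | step 5 | (3R,6S)-3-bromo-6-[(1S,5R)-5-chloro-4-methylcyclohex-3-en-1-yl]-2,2,6-trimethyloxane | CC1(C)O[C@](C)([C@H]2CC=C(C)[C@H](Cl)C2)CC[C@H]1Br
F2 | step 1 | [(3R,6S)-2,2,6-trimethyl-6-[(1S)-4-methylcyclohex-3-en-1-yl]oxan-3-yl]mercury trifluoroacetate | CC1(C)O[C@](C)([C@H]2CCC(C)=CC2)CC[C@H]1[Hg]OC(=O)C(F)(F)F
F3 | step 1 | bromo[(3R,6S)-2,2,6-trimethyl-6-[(1S)-4-methylcyclohex-3-en-1-yl]oxan-3-yl]mercury | CC1(C)O[C@](C)([C@H]2CCC(C)=CC2)CC[C@H]1[Hg]Br
F0 | step 4 | none | none
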